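**Remark on the chemistry (assumption):** margaspidin has no stereocentre. Hydroxypyranones and polycarbonyl compounds are each drawn as one tautomer, although they are tautomeric mixtures.

## The problem

Margaspidin 14 is two hexasubstituted benzene rings joined through one methylene carbon. Ring A is a 2,4,6-trihydroxy-3-methylphenyl butyl ketone; ring B is the same ring with the oxygen para to the butanoyl group methylated. The rings therefore differ in one O-methyl group among six ring oxygens. A route through free phenols must methylate one hydroxyl out of several, and must then join two nucleophiles of almost equal reactivity through one carbon without forming the two symmetrical dimers. The bridge is also labile: methylene-bridged polyhydroxyaryl ketones exchange their halves in base or acid, and the polyphenolates oxidise in air.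

The feature that opens another way lies in the ring atoms themselves. In each ring the butanoyl-bearing carbon lies between two hydroxyl-bearing carbons. The oxygen para to it (OH in ring A, OCH3 in ring B) lies between the methyl-bearing carbon and the bridge-bearing carbon. Those five ring carbons map onto C2 to C6 of a 3,5-disubstituted 4-oxy-2H-pyran-2-one carrying a 2-oxopentyl chain at C6:

- lactone carbon C2 and enol carbon C6 become the two C–OH carbons;
- C4–O becomes the para oxygen, so a 4-methoxy group is the methoxy group of ring B;
- C5 carries the methyl group;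
- C3, the nucleophilic carbon of a 4-hydroxypyranone, carries the bridge;
- the side-chain methylene becomes the butanoyl-bearing carbon.

Margaspidin 14 is thus a constitutional isomer (C24H30O8) of the methylene-bis-pyranone 10. Because every ring position is substituted, the bridge-bearing carbon has no hydrogen, which closes off the competing aldol mode of folding.

## Retrosynthesis

**14 to 10.** In each ring the bond between the butanoyl-bearing carbon and the hydroxyl-bearing carbon next to the bridge carbon is cut (retro-Claisen), and that carbon is reconnected as a lactone to the oxygen on the far side of the methyl-bearing carbon. This gives the bis-pyranone 10. Cutting the aryl–CH2 bond instead would leave two finished rings that must be told apart in the coupling. The chosen cut removes both benzene rings and all five phenols at once; 10 has one acidic OH and is built from one small pyranone used twice. The forward reaction must open both lactones and close both rings by Claisen condensation, through 11, 12 and 13, without touching the bridge.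

**10 to 9.** The O–CH3 bond is cut. The precursor 9 is a symmetrical bis(4-hydroxypyranone) whose two OH groups are equivalent and are its only strongly acidic sites. The regiochemical question of the target (which of six oxygens carries the methyl group) shrinks to a mono-methylation of two equivalent hydroxyls. The forward reaction must alkylate O4 and not the lactone carbonyl oxygen, and must stop after one methyl group.

**9 to 6 and 7.** Both C3–CH2 bonds are cut. The bridge then comes from formaldehyde 7 and two molecules of pyranone 6 by Knoevenagel condensation to 8 and Michael addition. This is a homodimerisation, so no cross-selectivity is asked for. A directed union of two different pyranones would cost extra steps only to save the later desymmetrisation. The forward reaction needs C3 of 6 to outrun the side-chain methylene as nucleophile.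

**6 to 4 and 5.** The bond between the side-chain methylene and the side-chain carbonyl is cut. Pyranone 4 is a masked triketide; amide 5 delivers the butanoyl starter unit. The alternative of carrying the full open triketo ester chain is avoided because such chains fold prematurely. The forward reaction is a lateral acylation of the dianion of 4 at its 6-methyl group.

**4 to 3 to 1 and 2.** The lactone C–O bond of 4 is cut to give the diketo ester 3. Its C4–C5 bond is then cut to give the commercial keto ester 1 and amide 2. Both forward steps are standard dianion and lactonisation chemistry.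

## Roads not taken

**Alternative 1:** (the obvious route) One aryl–CH2 bond of 14 is cut. The forward key step is the condensation of 1-(2,4,6-trihydroxy-3-methylphenyl)butan-1-one A2 and its 4-O-methyl ether, aspidinol A3, with formaldehyde 7. A directed variant would pass through the aminomethyl (Mannich) derivative A4 of A2 and its ortho-quinone methide. Both monomers would come from 2-methylbenzene-1,3,5-triol A1 by Friedel–Crafts butanoylation and a mono-O-methylation. This is about two steps shorter than the chosen plan. Its weaknesses are structural:
- A2 and A3 are nucleophiles of nearly equal reactivity, so the one-carbon union gives both symmetrical dimers beside 14.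
- The conditions that form the quinone methide also let the product exchange its halves.
- A3 requires methylation of one of three phenols of A2 while the free ring carbon of A2 competes as a C-nucleophile.
- Both benzene rings are bought, not made.

The chosen plan makes the bridge by homodimerisation and places the methyl group before any phenol exists. It does not avoid a selectivity problem at the methylation; it reduces it from one oxygen among several different ones to one of two equivalent ones.

**Alternative 2:** Only ring B is folded. Ring B is cut as in the chosen plan while ring A is kept aromatic. The precursor is the pyranone methyl ether A6, made by O-methylation of the arylmethyl-pyranone A5, which in turn comes from A2, pyranone 6 and formaldehyde 7. The cross-coupling of two different nucleophiles returns, with both symmetrical dimers as by-products. The methylation of the pyranone OH of A5 must compete with three phenols. Two different ring syntheses are needed where the chosen plan uses one building block twice, and the step count is no lower.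

**Alternative 3:** The bridge is taken as an oxidised C-methyl group, copying its presumed biological origin. The aryl–CH2 bond on the side of ring B is cut. The forward key step is dehydrogenation of 1-(2,4,6-trihydroxy-3,5-dimethylphenyl)butan-1-one A7 to the ortho-quinone methide A8 and its capture by A3. An oxidant cannot distinguish the methyl groups of A7 from the two remaining aryl methyl groups and the new diarylmethane CH2 of the product, nor from the electron-rich A3. Over-oxidation and quinone formation are the expected outcome, and A3 still has to be made by a selective O-methylation.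

Key step: step 6

## Route

Step 1
Reactants: 1 ethyl 3-oxopentanoate; 2 N-methoxy-N-methylacetamide
Product: 3 ethyl 4-methyl-3,5-dioxohexanoate
Conditions: LiN(iPr)2 (2.1 equiv), THF, 0 °C; then 2, −78 → 0 °C; aq. HCl
Reagents that add atoms: none
Why: The dianion of the β-keto ester reacts at its more basic γ-carbon (C4), and the N-methoxy-N-methylamide stops at the ketone because its tetrahedral lithium chelate survives until work-up (γ-acylation of a β-keto ester dianion, Weinreb ketone synthesis).

Step 2
Reactants: 3 ethyl 4-methyl-3,5-dioxohexanoate
Product: 4 4-hydroxy-5,6-dimethyl-2H-pyran-2-one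
Conditions: DBU (1.2 equiv), toluene, reflux; then aq. HCl
Reagents that add atoms: none
Why: The enol oxygen at C5 attacks the ester carbonyl and ethanol is lost, the standard base-mediated lactonisation of 3,5-diketo esters to 4-hydroxy-2-pyranones.

Step 3
Reactants: 4 4-hydroxy-5,6-dimethyl-2H-pyran-2-one; 5 N-methoxy-N-methylbutanamide
Product: 6 4-hydroxy-5-methyl-6-(2-oxopentyl)-2H-pyran-2-one
Conditions: LiN(iPr)2 (2.2 equiv), THF–DMPU, −78 °C; then 5, −78 → −20 °C; aq. HCl
Reagents that add atoms: none
Why: After the OH, the second equivalent of base removes a proton from the 6-methyl group, the only carbon acid vinylogous to the lactone carbonyl (the 5-methyl group is cross-conjugated), and the dianion is acylated there (lateral metalation and acylation of 4-hydroxy-6-methyl-2-pyranone dianions).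

Step 4
Reactants: 6 4-hydroxy-5-methyl-6-(2-oxopentyl)-2H-pyran-2-one (two molecules); 7 formaldehyde
Product: 9 3,3'-methylenebis[4-hydroxy-5-methyl-6-(2-oxopentyl)-2H-pyran-2-one], via 3-methylidenepyran-2,4-dione 8 (not isolated)
Conditions: 37% aq. CH2O (0.5 equiv per 6), EtOH, 40 °C
Reagents that add atoms: none
Why: Knoevenagel condensation at the enolic C3 gives the Michael acceptor 8, which a second molecule of 6 attacks at C3 (Knoevenagel–Michael sequence, well known for 4-hydroxy-2-pyranones and 4-hydroxycoumarins); without added base C3 should be far more nucleophilic than the side-chain methylene.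

Step 5
Reactants: 9 3,3'-methylenebis[4-hydroxy-5-methyl-6-(2-oxopentyl)-2H-pyran-2-one]
Product: 10 3-{[4-hydroxy-5-methyl-2-oxo-6-(2-oxopentyl)-2H-pyran-3-yl]methyl}-4-methoxy-5-methyl-6-(2-oxopentyl)-2H-pyran-2-one
Conditions: Me2SO4 (1.0 equiv), K2CO3 (1.0 equiv), acetone, 25–40 °C
Reagents that add atoms: dimethyl sulfate, COS(=O)(=O)OC
Why: The two equivalent pyranone OH groups are the only sites that carbonate ionises to a useful extent, and potassium pyranonates are methylated by dimethyl sulfate mainly at O4 to give 4-methoxy-2-pyranones (O-alkylation of a vinylogous acid). The step is a desymmetrisation under stoichiometric control, expected to be near-statistical at worst, with unreacted 9 recovered and recycled.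

Step 6
Reactants: 10 3-{[4-hydroxy-5-methyl-2-oxo-6-(2-oxopentyl)-2H-pyran-3-yl]methyl}-4-methoxy-5-methyl-6-(2-oxopentyl)-2H-pyran-2-one
Product: 14 margaspidin, via ring-B-opened methyl ester 11 (not isolated), via half-folded pyranone 12 (not isolated), via ring-A-opened methyl ester 13 (not isolated)
Conditions: Mg(OMe)2 (8 equiv), MeOH, reflux, Ar; then cold 1 M HCl
Reagents that add atoms: none
Why: Methoxide opens each lactone at C2 to the magnesium-chelated methyl ester of a masked 3,5,7-triketo acid (11, then 13); the side-chain methylene, now between two ketone carbonyls, attacks that ester carbon in a Claisen condensation, and loss of methoxide followed by enolisation gives the benzene ring, so the net change is a double isomerisation. The closest known reaction type is the magnesium methoxide conversion of 6-(2-oxoalkyl)-4-hydroxy- and 4-methoxy-2-pyranones into acylphloroglucinols, the laboratory counterpart of the Claisen ring closure of a butanoyl-primed tetraketide in acylphloroglucinol biosynthesis. Each ring closes in the 6-(enolexo)-exo-trig mode; no stereocentre is formed, and the methyl-bearing sp3 carbons of 11 and 13 become ring carbons. The step needs Claisen and not aldol folding: the bridge-bearing carbon (pyranone C3) has no hydrogen, so an aldol closure from it onto the side-chain ketone would create a quaternary centre, cannot aromatise and can only revert, while the Claisen product is withdrawn as a chelated aryl ketone. In ring B the former C3=C4 bond of the pyranone holds the ester carbon and the chain cis, as the closure requires, and fixes the methoxy group para to the butanoyl group. Methoxide in methanol is chosen because its addition at C4 of the methoxypyranone is degenerate and because the methyl ester it forms is the Claisen acceptor. The neutral methoxypyranone should open first (giving 12) and the 4-oxido pyranone of ring A second.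

## Compound list

1 | ethyl 3-oxopentanoate | CCC(=O)CC(=O)OCC | starting material
2 | N-methoxy-N-methylacetamide | CC(=O)N(C)OC | starting material
3 | ethyl 4-methyl-3,5-dioxohexanoate | CCOC(=O)CC(=O)C(C)C(C)=O | intermediate
4 | 4-hydroxy-5,6-dimethyl-2H-pyran-2-one | CC1=C(C)C(O)=CC(=O)O1 | intermediate
5 | N-methoxy-N-methylbutanamide | CCCC(=O)N(C)OC | starting material
6 | 4-hydroxy-5-methyl-6-(2-oxopentyl)-2H-pyran-2-one | CCCC(=O)CC1=C(C)C(O)=CC(=O)O1 | intermediate
7 | formaldehyde | C=O | starting material
8 | 5-methyl-3-methylidene-6-(2-oxopentyl)-2H-pyran-2,4(3H)-dione (not isolated) | CCCC(=O)CC1=C(C)C(=O)C(=C)C(=O)O1 | intermediate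
9 | 3,3'-methylenebis[4-hydroxy-5-methyl-6-(2-oxopentyl)-2H-pyran-2-one] | CCCC(=O)CC1=C(C)C(O)=C(CC2=C(O)C(C)=C(CC(=O)CCC)OC2=O)C(=O)O1 | intermediate
10 | 3-{[4-hydroxy-5-methyl-2-oxo-6-(2-oxopentyl)-2H-pyran-3-yl]methyl}-4-methoxy-5-methyl-6-(2-oxopentyl)-2H-pyran-2-one | CCCC(=O)CC1=C(C)C(O)=C(CC2=C(OC)C(C)=C(CC(=O)CCC)OC2=O)C(=O)O1 | intermediate
11 | methyl (2E)-2-{[4-hydroxy-5-methyl-2-oxo-6-(2-oxopentyl)-2H-pyran-3-yl]methyl}-3-methoxy-4-methyl-5,7-dioxodec-2-enoate (not isolated; C4 racemic) | COC(=O)/C(CC1=C(O)C(C)=C(CC(=O)CCC)OC1=O)=C(/OC)C(C)C(=O)CC(=O)CCC | intermediate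
12 | 3-[(3-butanoyl-2,4-dihydroxy-6-methoxy-5-methylphenyl)methyl]-4-hydroxy-5-methyl-6-(2-oxopentyl)-2H-pyran-2-one (not isolated) | CCCC(=O)c1c(O)c(C)c(OC)c(CC2=C(O)C(C)=C(CC(=O)CCC)OC2=O)c1O | intermediate
13 | methyl 2-[(3-butanoyl-2,4-dihydroxy-6-methoxy-5-methylphenyl)methyl]-4-methyl-3,5,7-trioxodecanoate (not isolated; mixture of stereoisomers and tautomers) | COC(=O)C(Cc1c(O)c(C(=O)CCC)c(O)c(C)c1OC)C(=O)C(C)C(=O)CC(=O)CCC | intermediate
14 | margaspidin, 1-{3-[(3-butanoyl-2,4-dihydroxy-6-methoxy-5-methylphenyl)methyl]-2,4,6-trihydroxy-5-methylphenyl}butan-1-one | CCCC(=O)c1c(O)c(C)c(O)c(Cc2c(O)c(C(=O)CCC)c(O)c(C)c2OC)c1O | target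

## Step count and risk

Total step count: 6. Longest linear sequence: 6 steps (1 to 14; pyranone 6 enters step 4 twice).

**Step 6 (key step).** Three processes may interfere:
- stalling after the first fold, because the ring-A pyranone is present as its 4-oxido anion and resists addition of methoxide;
- exchange of the two halves across the methylene bridge once phenolates are present, giving symmetrical dimers;
- air oxidation of the polyphenolate during work-up.

Fallback, from 6 back to 14: the rings are folded before they are bridged.
- Pyranone 6 alone is folded with Mg(OMe)2 in methanol to 1-(2,4,6-trihydroxy-3-methylphenyl)butan-1-one F1.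
- A second portion of 6 is O-methylated (Me2SO4, K2CO3, acetone) to 4-methoxy-5-methyl-6-(2-oxopentyl)-2H-pyran-2-one F2, which is folded in the same way to 1-(2,6-dihydroxy-4-methoxy-3-methylphenyl)butan-1-one F3.
- F1 is aminomethylated at its one free ring carbon with dimethylmethyleneiminium iodide to 1-{3-[(dimethylamino)methyl]-2,4,6-trihydroxy-5-methylphenyl}butan-1-one F4.
- F4 is heated with F3 in dioxane; loss of dimethylamine gives the ortho-quinone methide, which F3 captures at its free ring carbon to give 14.

**Step 5.** Over-methylation to the bis-ether, and methylation at the lactone carbonyl oxygen to the isomeric 2-methoxy-4-pyranone, are the likely losses. The two OH groups are equivalent, so selectivity for the monoether rests on stoichiometry only.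

Fallback, from 4 back to 10: a directed assembly.
- Pyranone 4 is methylated (Me2SO4, K2CO3, acetone) to 4-methoxy-5,6-dimethyl-2H-pyran-2-one F5.
- Rieche formylation at C3 (Cl2CHOMe, TiCl4, CH2Cl2) gives 4-methoxy-5,6-dimethyl-2-oxo-2H-pyran-3-carbaldehyde F6.
- Reductive Knoevenagel alkylation of a second molecule of 4 with F6 (Hantzsch ester, catalytic L-proline) gives 3-[(4-hydroxy-5,6-dimethyl-2-oxo-2H-pyran-3-yl)methyl]-4-methoxy-5,6-dimethyl-2H-pyran-2-one F7.
- Threefold deprotonation of F7 (LiN(iPr)2, 3.3 equiv) and acylation of both 6-methyl groups with 5 gives 10.

**Step 3.** Aggregation and low solubility of the dianion may slow the acylation. Proton transfer from the α-methylene of amide 5 to the dianion would return 4.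

Fallback, from 4 back to 6: the reacting species is changed to a soluble monoanion.
- Pyranone 4 is O-benzylated (BnBr, K2CO3) to 4-(benzyloxy)-5,6-dimethyl-2H-pyran-2-one F8.
- The monoanion of F8 (LiN(iPr)2, 1.1 equiv, −78 °C) is acylated with 5 to 4-(benzyloxy)-5-methyl-6-(2-oxopentyl)-2H-pyran-2-one F9.
- Hydrogenolysis (H2, Pd/C, EtOAc) gives 6.

**Step 4.** Condensation of formaldehyde at the side-chain methylene, which lies between the ketone and C6, may compete with reaction at C3 and lead to oligomers.

Fallback, from 4 back to 9: the bridge is made before the side chains.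
- Pyranone 4 is dimerised with formaldehyde 7 to 3,3'-methylenebis(4-hydroxy-5,6-dimethyl-2H-pyran-2-one) F10.
- Fourfold deprotonation of F10 (LiN(iPr)2, 4.4 equiv) and acylation of both 6-methyl groups with 5 gives 9.

## Further compounds

F1 | step 6 | 1-(2,4,6-trihydroxy-3-methylphenyl)butan-1-one | CCCC(=O)c1c(O)cc(O)c(C)c1O
F2 | step 6 | 4-methoxy-5-methyl-6-(2-oxopentyl)-2H-pyran-2-one | CCCC(=O)CC1=C(C)C(OC)=CC(=O)O1
F3 | step 6 | 1-(2,6-dihydroxy-4-methoxy-3-methylphenyl)butan-1-one (aspidinol) | CCCC(=O)c1c(O)cc(OC)c(C)c1O
F4 | step 6 | 1-{3-[(dimethylamino)methyl]-2,4,6-trihydroxy-5-methylphenyl}butan-1-one | CCCC(=O)c1c(O)c(C)c(O)c(CN(C)C)c1O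
F5 | step 5 | 4-methoxy-5,6-dimethyl-2H-pyran-2-one | CC1=C(C)C(OC)=CC(=O)O1
F6 | step 5 | 4-methoxy-5,6-dimethyl-2-oxo-2H-pyran-3-carbaldehyde | CC1=C(C)C(OC)=C(C=O)C(=O)O1
F7 | step 5 | 3-[(4-hydroxy-5,6-dimethyl-2-oxo-2H-pyran-3-yl)methyl]-4-methoxy-5,6-dimethyl-2H-pyran-2-one | CC1=C(C)C(O)=C(CC2=C(OC)C(C)=C(C)OC2=O)C(=O)O1
F8 | step 3 | 4-(benzyloxy)-5,6-dimethyl-2H-pyran-2-one | CC1=C(C)C(OCc2ccccc2)=CC(=O)O1
F9 | step 3 | 4-(benzyloxy)-5-methyl-6-(2-oxopentyl)-2H-pyran-2-one | CCCC(=O)CC1=C(C)C(OCc2ccccc2)=CC(=O)O1
F10 | step 4 | 3,3'-methylenebis(4-hydroxy-5,6-dimethyl-2H-pyran-2-one) | CC1=C(C)C(O)=C(CC2=C(O)C(C)=C(C)OC2=O)C(=O)O1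
A1 | alternative 1 | 2-methylbenzene-1,3,5-triol | Cc1c(O)cc(O)cc1O
A2 | alternative 1 | 1-(2,4,6-trihydroxy-3-methylphenyl)butan-1-one | CCCC(=O)c1c(O)cc(O)c(C)c1O
A3 | alternative 1 | 1-(2,6-dihydroxy-4-methoxy-3-methylphenyl)butan-1-one (aspidinol) | CCCC(=O)c1c(O)cc(OC)c(C)c1O
A4 | alternative 1 | 1-{3-[(dimethylamino)methyl]-2,4,6-trihydroxy-5-methylphenyl}butan-1-one | CCCC(=O)c1c(O)c(C)c(O)c(CN(C)C)c1O
A5 | alternative 2 | 3-[(3-butanoyl-2,4,6-trihydroxy-5-methylphenyl)methyl]-4-hydroxy-5-methyl-6-(2-oxopentyl)-2H-pyran-2-one | CCCC(=O)CC1=C(C)C(O)=C(Cc2c(O)c(C)c(O)c(C(=O)CCC)c2O)C(=O)O1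
A6 | alternative 2 | 3-[(3-butanoyl-2,4,6-trihydroxy-5-methylphenyl)methyl]-4-methoxy-5-methyl-6-(2-oxopentyl)-2H-pyran-2-one | CCCC(=O)CC1=C(C)C(OC)=C(Cc2c(O)c(C)c(O)c(C(=O)CCC)c2O)C(=O)O1
A7 | alternative 3 | 1-(2,4,6-trihydroxy-3,5-dimethylphenyl)butan-1-one | CCCC(=O)c1c(O)c(C)c(O)c(C)c1O
A8 | alternative 3 | 2-butanoyl-3,5-dihydroxy-4-methyl-6-methylidenecyclohexa-2,4-dien-1-one | CCCC(=O)C1=C(O)C(C)=C(O)C(=C)C1=O
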